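The pitfall of a dilution series is to watch J alone: at 120 min J reads 14 % in the south-west run and 11 % in the south run, while Q reads 27 % and 55 %.

| setting | south-west | south | blue | violet | red | green |
|---|---|---|---|---|---|---|
| G | 0.012 M | 0.037 M | 0.015 M | 0.025 M | 0.040 M | 0.060 M |
| remark | run made earlier | run made earlier |  |  |  |  |
| time |  |  | 4.0 h | 4.0 h | 4.0 h | 4.0 h |

- south-west (time / min: J / %, Q / %, D / %): 25.0: 4, 9, 2; 50.0: 8, 16, 1; 80.0: 11, 26, 2; 90.0: 15, 25, 2; 120: 14, 27, 1
- south (time / min: J / %, Q / %, D / %): 25.0: 5, 26, 2; 50.0: 8, 42, 1; 80.0: 9, 46, 0; 90.0: 11, 52, 0; 120: 11, 55, 1

(scatter of a reading: 1.5 percentage points)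

- in percentages every species weighs as the G in it: one Q or D counts as two
- a reading or a percentage of J counts all its forms, free or not
- "hardly changes" means that all values lie within two and a half points (for a concentration: within two and a half percent of the largest)

- share of J in all that became J or Q or D or X for blue, violet, red, green, in this order
- the course of these numbers from the first flask to the last (rises, then falls / falls all the way / hardly changes / falls, then rises / rises all the way)

If J arises from one G and Q from two, then at like conversion the ratio of J to Q falls inversely with the charge, so their ratio times the charge should stay roughly constant. At 120 min this product reads 0.00622 M in the south-west run and 0.00740 M in the south run, with a mean of 0.00681 M. This mean, a reading with the scatter of its runs, is the crossover concentration, the charge of G at which this reckoning puts J equal to Q (in the trade, an effective molarity). At that same time D reads 1 % in both runs, less than J, so it is dropped here as a small correction, and the share of J is reckoned as the crossover concentration over the crossover concentration plus the charge. That reckoning gives 31.2 % for blue and 10.2 % for green.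

The forecast gives 35 %, 26.5 %, 20 % and 15.5 %, higher than this reckoning at blue and at green, and in it the share falls all the way. Its ground: “dilution should still favour the ring, so the share falls throughout”.

The flasks give 27.9 %, 21.2 %, 16.2 % and 12.6 %, and the share falls all the way.

    G + J → D (k = 14.6 /M/h)
    2 G ⇌ Q (K = 760 /M, k = 14.5 /M/h)
    J ⇌ X (K = 0.350, k = 1.35 /h)
    G + J ⇌ L, settled at all times (K = 74.0 /M)
    G → J (k = 0.159 /h)

Blue at 4.00 h holds J at 20.5 % with its bound form L counted, Q at 41.2 % and X at 5.52 %, and in blue the forward half-life of free J by the step to X alone, 0.51 h, is short against the time. The crossover concentration put 31.2 % on blue, higher than the flask's 27.9 %. On violet it gives 21.4 %, and the flask gives 21.2 %.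

The runs are calculated for substances that don't exist; noise was put on by code.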